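All constants are invented; the rest is arithmetic.

D in this flask is best counted in turnovers of the catalyst, so here is the quick number on that footing.

    L + Z ⇌ L.Z, settled at all times (K1 = 15 M⁻¹)
    E + L + Z → Z + D (k2 = 161 M⁻² s⁻¹)
    G ⇌ L, rate k3*(csat - [L]) (k3 = 0.428 s⁻¹, csat = 98 mM)
    Z + Z ⇌ Z2 (K4 = 37500 M⁻¹, k4 = 26.0 M⁻¹ s⁻¹)

E 0.20 M; G 98 mM (held); Z 4.0 mM; time 20 s

* D at 20 s, in percent of the E charged
* concentration of L in solution at 10 s, in percent of saturation
* the change that raises the amount of D at 20 s, in percent of the E charged most ("none" if none brings more than 2 percentage points) (Friday's / Wednesday's / Tuesday's / none)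
* amount of D at 20 s, in percent of the E charged, after Tuesday's

- Friday's: doubling the amount of Z, all else as stated
- Wednesday's: doubling the saturation concentration of G, all else as stated
- Tuesday's: doubling the transfer coefficient of step 3, all else as stated

- where a step has two of a species, its rate is k times that concentration squared, and two are used at each turn
- at the start none of L is dissolved
- run time (flask): 20 s

A catalyst held as Z or L.Z in a saturated solution, with E as charged, turns over at 1.28 s⁻¹, its turnover frequency. So 20 s allow 25.6 turnovers. This turnover budget stands against the 50.0 that the charge of E asks for, which puts the ceiling on D at 51.1%. The hunch that gas holds D back fails on amount: transfer can bring 419% of the E charged by then, more than that ceiling, and its lag of 2.34 s is shorter than the run.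

The pairing of Z into Z2 costs more. At saturation 40.5% of the monomeric catalyst is free Z. Take x as twice the forward pairing constant, times that share squared, times the charge of Z, times the time, here 0.682. The mean share of catalyst still monomeric is then the logarithm of one plus x, divided by x, or 76.2%.

Ceiling, share and lag give 34.4% for y, to be read as high, since E is held at its charge. Where transfer matches use at 10 s, [L] stands at 90.9% of saturation. Tuesday's brings the lag down to 1.17 s, giving 36.7%. Friday's multiplies D by 1.65 and Wednesday's by 1.46, so this reckoning picks Friday's.

The forecast gave 25.7%, 91.2%, 28.7% and Wednesday's: “Wednesday's narrowly wins”.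

The flask gives 25.8%, 91.8% and 28.7%, with Wednesday's best at 12 percentage points against 9.5 points for Friday's, so the reckoning parts from it on y, on the yield after Tuesday's and on the choice, and comes near it on [L] at 10 s. At 2.00 s, Z2 already holds 17.6% of the catalyst while [L] stands at 53.5% of saturation. Of the budget of 25.6, the flask used 12.9 turnovers, about half. The neighbour with 0.0024 M of Z has the same budget per catalyst and reaches 19.0%, which is 15.8 turnovers.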